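(All runs stem from a simulated flask for an exercise, and the scatter is random.)

A millimolar of target means little until I hold it against the substrate that could have become it, so I read each run on a clock of my own. At 31 min the west run stands at 0.358 on that clock, the natural logarithm of substrate charged over substrate not yet turned, which is the ordinate of a first-order plot. If the rate is first order in substrate and the partner follows the same course, the substrate charge drops out of the clock.

| flask | substrate | partner | target | time |
|---|---|---|---|---|
| west | 300 mM | 360 mM |  |  |
| east | 180 mM | 240 mM |  |  |
| north | 150 mM | 360 mM |  |  |
| north-east | 300 mM | 360 mM | 150 mM |  |
| south | 99.0 mM | 120 mM |  | 31 min |

- west run (time / min: [target] / mM): 5.2: 40.8; 10: 60.5; 16: 76.4; 21: 81.8; 26: 83.6; 31: 90.3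
- east run (time / min: [target] / mM): 5.2: 13.9; 10: 21.5; 16: 31.2; 21: 32.9; 26: 33.4; 31: 36.7
- north run (time / min: [target] / mM): 5.2: 24.2; 10: 32.0; 16: 44.4; 21: 47.2; 26: 54.3; 31: 53.5
- north-east run (time / min: [target] / mM): 5.2: 187.9; 10: 208.3; 16: 227.7; 21: 229.8; 26: 235.4; 31: 240.8

(each reading ± 2 mM)

- Overall: substrate + partner -> target.
- Constant volume, constant temperature.
- A reading of a species includes what of it is bound.
- An order is taken over about fifteen percent of the charge, up and down.

- the exponent of [partner] in the starting rate at the charge of the west run (at the point where two percent of the substrate have become target)
- the exponent of [substrate] in the starting rate at the charge of the west run (at the point where two percent of the substrate have become target) (one fixed amount of target, the same in the runs compared)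
- target in the south run at 31 min, as a share of the substrate charged

Which numbers must I know well for the south run? The added target matters little: counting target made beyond its charge, the north-east run stands at 0.360. The scatter stands at 5.45% of the last east reading, and an estimate scaled from that reading carries about that share. The partner exponent matters more: the south run has half the partner of the east run, so an error of 0.5 in that exponent moves the answer by a factor of 1.41.

Now the number itself. A first round, west against east at 0.228, gives an exponent of 1.11. Putting that answer back, I see that making target has cost the west run 25.1% of its partner and the east run 15.3%, so the pair is unequal. Making target has cost the north run 14.9%, close to the east share, so the second round takes north at 0.441 against east and gives 1.63. The west clock over the north clock is 0.812, and the ratio of partner remaining, raised to that exponent, gives 0.812. West has twice the substrate of north at the same partner charge, and I keep a substrate exponent of one as a working value, though both of those numbers come from the same readings. Scaling the east clock down gives my estimate for the south run, a clock of 0.0738, which is 7.11% of its substrate.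

The forecast gives 1.4 for partner, 0.72 for substrate and 8.5% for the south run, and it reads the north-east run thus: “So target neither inhibits nor reverses”. Its substrate exponent stands lower than mine, its partner exponent stands lower than mine, and its south share stands higher than mine.

The simulation gives 1.4 for partner, 1.1 for substrate and 6.83% for the south run.

    substrate + 2 partner → target + partner (1.176 M⁻² min⁻¹)
    2 partner ⇌ idle reagent dimer, settled at all times (3.360 M⁻¹)
    partner → lost reagent (0.07920 min⁻¹)

The south clock ends at 0.0708, below the 0.358 of the west run. Within the south run itself, the passing of partner into lost reagent holds the clock down: without that step the south run turns 18.0% of its substrate, a clock of 0.199, which is 2.81 times as far. On the same clock, the north run reaches 0.288 at 13.0 min, earlier than the west run at 15.6 min.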